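0.0393 /min: that reading is what I carry through this flask. In Sunday's run target stands at 34.4% after 3.00 min, with substrate down to 3.8%, and at 31.8% after 5.00 min. So I define the loss constant k_L, the fraction of the target present that goes per minute once its supply has faded; with the gas held, it is a pseudo-first-order constant. The drop is 2.6 percentage points against a scatter of 1 point per reading, so k_L is rough.

the same everywhere: substrate 20 mM; gas phase 0.64 mM (held)

| charge | catalyst | remark | time |
|---|---|---|---|
| Tuesday's | 0.10 mM | run made earlier |  |
| Sunday's | 0.22 mM | run made earlier |  |
| flask | 0.15 mM |  | 8.0 min |

- Tuesday's (time / min: target / %, substrate / %): 1.00: 20.1, 62.3; 2.00: 27.8, 38.3; 3.00: 29.4, 21.6; 4.00: 29.8, 11.7; 5.00: 29.9, 8.4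
- Sunday's (time / min: target / %, substrate / %): 0.417: 22.7, 64.5; 1.33: 34.6, 24.6; 2.00: 34.3, 11.0; 3.00: 34.4, 3.8; 5.00: 31.8, 0

(readings scatter by 1 percentage point)

- how much target there is at 8.0 min, in percent of the substrate charged
- the change that raises the amount of target at 8.0 min, in percent of the substrate charged most ("none" if none brings more than 2 percentage points) (midnight / dawn / spring / none)
- amount of target at 8.0 min, in percent of the substrate charged, after spring

- midnight: doubling the amount of catalyst, all else as stated
- dawn: doubling the transfer coefficient of the gas phase, all else as stated
- spring: doubling the saturation concentration of gas phase, all else as stated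

- at the start none of the gas phase is in solution

I solve the flask at both ends and join them. The early end is a plateau: Tuesday's run reaches 29.9% and Sunday's 34.4%, and interpolating on catalyst gives 31.8% for the flask. The first-order constants of substrate, 0.487 /min and 1.06 /min, stand roughly as the catalyst charges do, so I scale Sunday's join by catalyst and get t_j = 4.40 min for the flask. From there k_L takes over, and target at 8.0 min is 27.6%.

Midnight puts 0.300 mM of catalyst in the flask, above Sunday's 0.22 mM, so I have to extend the plateau line past both runs, to 37.4%. The join moves to 2.20 min, and k_L then gives 29.8% at 8.0 min. That is a gain of 2.2 points against a margin of 2 points and a scatter of 1 point per reading, and it rests on an extrapolated plateau, so I do not count on it. The gas never varies in these runs, so I assume k_L grows with dissolved gas. Spring then doubles it and gives 23.9%, and dawn leaves the saturation where it stands. My choice is none.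

The forecast gives 29%, none and 24% after spring, reasoning that “dissolved gas appears to divert substrate to something else”, and its first number stands above my 27.6%.

The flask gives 28.8%, with none as the best change: midnight moves target by −0.56 points, dawn by −0.13 points, and spring leaves 21.5%, 2.4 points below my figure.

    gas phase ⇌ dissolved gas, rate k1*(csat - [dissolved gas]) (kL = 2.70 /s)
    substrate + dissolved gas + catalyst → catalyst + target (k = 1.40 × 10⁵ /M²/s)
    dissolved gas + target → over-reaction product (k = 2.40 /M/s)
    target ⇌ isomer of the product (K = 1.70, k = 0.0370 /s)

Between 4.00 min and 8.00 min the over-reaction product in the flask goes from 9.66% to 20.8%, while target goes from 32.1% to 28.8%. Applied to that 32.1%, k_L gives 27.4%.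

For the same flask read at 15 min, k_L applied to 28.8% gives 21.9%. The computed value is 22.8%.

(The data come from a simulation with made-up constants; the scatter is artificial.)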